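**Strategy.** The eastern decalin (numbered C1–C10: ring C = C5–C10, ring D = C1–C5 and C10, C4 = gem-dimethyl carbon, C9 = quaternary carbon) is opened at C3–C4. Ring D is a cyclohexene whose six carbons map onto a hexatriene, so a pulegone-derived ring C carrying an acryloyl group at C10 and the isopropylidene at C5 is deprotonated to a 3-oxido-hexatriene; one 6π-electrocyclization closes ring D, forges the quaternary C4 and converges all C10 and enolate isomers into a single enone. Carbinol-to-C5 chirality transfer then places the C1=C10 alkene. The western decalin comes from an asymmetric Diels–Alder reaction; an axial dienolate alkylation unites the halves.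

Key step: step 14

Remark: the target is taken as the free bis(hydrogen sulfate) drawn; it is liberated from its pyridinium salt by cation exchange.
Remark: 2–4 are racemic, and both enantiomers of 4 are consumed in step 6. Compounds 11–14 (methyl-bearing carbon next to the masked or free ketone) and 18–20 (C10) are carried as epimer mixtures at one carbon, because that carbon is planarized later; the SMILES of 18 and 19 show the expected major epimer.
Remark: in the western decalin, ring A is the cyclohexene that carries the benzyl group and ring B is the other ring.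

Step 1
Reactants: 1 2-methylcyclohexane-1,3-dione
Product: 2 6-methyl-1,4-dioxaspiro[4.5]decan-7-one (racemic)
Conditions: HOCH2CH2OH (1.1 equiv), p-TsOH·H2O (cat.), benzene, reflux (Dean–Stark)
Reagents that add atoms: ethane-1,2-diol OCCO
Why: Acid-catalysed mono-ketalization masks the carbonyl that later activates the western quaternary carbon and leaves the other for diene construction; the methyl-bearing centre stays racemic, which is harmless because it is planarized in step 17.

Step 2
Reactants: 2 6-methyl-1,4-dioxaspiro[4.5]decan-7-one
Product: 3 6-methyl-1,4-dioxaspiro[4.5]dec-7-en-7-yl trifluoromethanesulfonate (racemic)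
Conditions: KN(SiMe3)2, THF, −78 °C; PhNTf2, −78 to 0 °C; aq. NH4Cl
Reagents that add atoms: N-phenylbis(trifluoromethanesulfonimide) O=S(=O)(N(c1ccccc1)S(=O)(=O)C(F)(F)F)C(F)(F)F
Why: Kinetic deprotonation should occur at the unhindered methylene and not at the methine flanked by ketal and carbonyl, and O-triflation of the potassium enolate then gives the enol triflate regioselectively.

Step 3
Reactants: 3 enol triflate
Product: 4 6-methyl-7-vinyl-1,4-dioxaspiro[4.5]dec-7-ene (racemic diene)
Conditions: Bu3SnCH=CH2, Pd(PPh3)4 (5 mol %), LiCl, THF, 65 °C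
Reagents that add atoms: tributyl(vinyl)stannane C=C[Sn](CCCC)(CCCC)CCCC
Why: Stille coupling of the enol triflate (oxidative addition, transmetalation, reductive elimination) should give the 1-vinylcyclohexene diene.

Step 4
Reactants: 5 2-(chloromethyl)-1,4-dimethoxybenzene (2,5-dimethoxybenzyl chloride); 6 2-(triphenyl-λ5-phosphanylidene)acetaldehyde
Product: 8 3-(2,5-dimethoxyphenyl)-2-(triphenyl-λ5-phosphanylidene)propanal, via phosphonium chloride 7 (not isolated)
Conditions: NaI (cat.), MeCN, 80 °C; then aq. NaOH, CH2Cl2, rt
Reagents that add atoms: none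
Why: C-Alkylation of the stabilized formyl ylide by the reactive benzylic halide, then deprotonation of the phosphonium salt, should give the α-benzyl ylide.

Step 5
Reactants: 8 α-benzyl formyl ylide; 9 acetaldehyde
Product: 10 (E)-2-(2,5-dimethoxybenzyl)but-2-enal
Conditions: MeCHO (excess), toluene, 90 °C (sealed tube)
Reagents that add atoms: none
Why: Wittig olefination by the stabilized α-substituted ylide should give the (E)-enal (methyl trans to formyl), the geometry that later places the secondary methyl cis to the benzyl group.

Step 6
Reactants: 4 racemic diene; 10 (E)-enal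
Product: 11 Diels–Alder adduct 5′-(2,5-dimethoxybenzyl)-1′,6′-dimethyl-3′,4′,4a′,5′,6′,7′-hexahydro-1′H-spiro[1,3-dioxolane-2,2′-naphthalene]-5′-carbaldehyde (4a′-H cis to benzyl, formyl trans to 4a′-H, (6′R)-methyl cis to benzyl, C1′ epimers)
Conditions: o-tolyl-CBS-oxazaborolidine·HNTf2 (20 mol %; antipode that leaves the Cα-Re face of 10 open), CH2Cl2, −78 to −40 °C, 4 and 10 in equimolar amounts
Reagents that add atoms: none
Why: Asymmetric Diels–Alder reaction under a cationic oxazaborolidine Lewis acid, a pure addition in which both enantiomers of 4 are taken up because the diene's methyl centre lies on a ring carbon outside the reacting termini and the catalyst decides the face: the enal β-carbon bonds to the unsubstituted vinyl terminus and its α-carbon to the ring terminus (ortho orientation), the formyl group is endo and only the Cα-Re face is open, so the quaternary carbon, the ring-fusion CH (H cis to benzyl) and the secondary methyl carbon (from the E-enal) should be set together, while the methyl-bearing centre of the diene gives the C1′ epimers and is erased in step 17.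

Step 7
Reactants: 11 Diels–Alder aldehyde
Product: 13 5′-(2,5-dimethoxybenzyl)-1′,5′,6′-trimethyl-3′,4′,4a′,5′,6′,7′-hexahydro-1′H-spiro[1,3-dioxolane-2,2′-naphthalene] (5′-methyl trans to 4a′-H and to 6′-methyl), via hydrazone 12 (not isolated)
Conditions: N2H4·H2O, KOH, diethylene glycol, 130 then 200 °C
Reagents that add atoms: none
Why: Wolff–Kishner reduction converts the neopentyl formyl group into the methyl group of the quaternary carbon and should leave the base-stable ketal, the alkene and the stereocentres untouched.

Step 8
Reactants: 13 ketal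
Product: 14 5-(2,5-dimethoxybenzyl)-1,5,6-trimethyl-3,4,4a,5,6,7-hexahydronaphthalen-2(1H)-one ((6R), 5-methyl trans to 6-methyl and to 4a-H, C1 epimers)
Conditions: PPTS (cat.), acetone/H2O, 40 °C
Reagents that add atoms: water O
Why: Mild acid-catalysed ketal hydrolysis should unmask the ketone as the β,γ-unsaturated isomer, the buffered conditions being chosen so that the alkene does not move into conjugation and the ring-fusion centre is not exposed to enolization.

Step 9
Reactants: 15 (S)-(−)-pulegone
Product: 16 (5S,6R)-5,6-dimethyl-2-(propan-2-ylidene)cyclohexan-1-one (trans)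
Conditions: LiN(i-Pr)2, THF, −78 °C; MeI, −78 to 0 °C
Reagents that add atoms: iodomethane CI
Why: Kinetic deprotonation of the enone at the α′-methylene gives the cross-conjugated lithium enolate, which is methylated; the new centre is re-enolized in step 10, so its configuration is irrelevant.

Step 10
Reactants: 16 trans-6-methylpulegone
Product: 17 (5S,6R)-6-(2-chloroethyl)-5,6-dimethyl-2-(propan-2-ylidene)cyclohexan-1-one
Conditions: LiN(i-Pr)2, THF, −78 to −30 °C; ClCH2CH2OTf, −78 to −20 °C
Reagents that add atoms: 2-chloroethyl trifluoromethanesulfonate ClCCOS(=O)(=O)C(F)(F)F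
Why: Alkylation of the tetrasubstituted α′-enolate by the primary triflate should occur on the face opposite the adjacent pseudoaxial C8 methyl group, giving quaternary C9 with the chloroethyl arm trans and the methyl group cis to the C8 methyl, the chloride end staying inert.

Step 11
Reactants: 17 chloroethyl enone
Product: 18 (5S,6R)-6-(2-chloroethyl)-5,6-dimethyl-2-(propan-2-ylidene)cyclohexan-1-ol (major epimer: OH cis to the two methyl groups)
Conditions: NaBH4, CeCl3·7H2O, MeOH, 0 °C
Reagents that add atoms: none
Why: Luche 1,2-reduction of the hindered enone gives the allylic alcohol (hydride expected anti to the two cis methyl groups); the carbinol configuration is irrelevant because C10 is planarized in step 14.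

Step 12
Reactants: 18 allylic alcohol
Product: 19 methyl carbonate of 18
Conditions: ClCO2Me, pyridine, DMAP (cat.), CH2Cl2, 0 °C to rt
Reagents that add atoms: methyl chloroformate COC(Cl)=O
Why: Acylation under nucleophilic catalysis installs the carbonate leaving group without generating an alkoxide that could displace the chloride.

Step 13
Reactants: 19 allylic carbonate
Product: 20 1-[(2R,3S)-2-(2-chloroethyl)-2,3-dimethyl-6-(propan-2-ylidene)cyclohexyl]prop-2-en-1-one (C10 epimers)
Conditions: Pd2(dba)3 (2.5 mol %), PPh3 (10 mol %), CO (3 atm), Bu3SnCH=CH2, DMF, 50 °C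
Reagents that add atoms: carbon monoxide [C-]#[O+]; tributyl(vinyl)stannane C=C[Sn](CCCC)(CCCC)CCCC
Why: Carbonylative Stille coupling of the allylic carbonate (ionization to the π-allylpalladium species with loss of carbon dioxide, CO insertion at the less hindered secondary terminus C10, vinyl transfer from tin) should give the β,γ-unsaturated vinyl ketone, whose C10 epimers both converge in step 14.

Step 14
Reactants: 20 allyl vinyl ketone
Product: 23 (7S,8R)-8-(2-chloroethyl)-4,4,7,8-tetramethyl-3,4,5,6,7,8-hexahydronaphthalen-1(2H)-one, via potassium dienolate 21 (not isolated), via potassium cyclohexadienolate 22 (not isolated)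
Conditions: KN(SiMe3)2 (0.95 equiv), THF (0.01 M), −78 °C to rt; aq. NH4Cl
Reagents that add atoms: none
Why: Deprotonation at C10, which is α to the ketone and allylic to C5=C4, gives the cross-conjugated dienolate 21, a 3-oxido-hexatriene C3=C2–C1(O−)=C10–C5=C4, whose thermal disrotatory 6π-electrocyclization forms the C3–C4 bond and the cyclohexadienolate 22; C-protonation at C2 then gives enone 23. The closest known reaction type is the alkoxide-accelerated 6π-electrocyclization of 3-oxido-hexatrienes to cyclohexenones, which proceeds at or below room temperature. Ring D is closed in the 6π-electrocyclic (6-endo) mode, and the same bond makes C4 the quaternary gem-dimethyl carbon. No new stereocentre is formed: C10 becomes trigonal, so both epimers of 20 give the same dienolate, and enolate geometrical isomers interconvert by proton exchange with residual ketone so that only the cyclizable (Z)-isomer is drained. The step needs periselectivity over intermolecular Michael addition to the vinyl ketone and over O-alkylation by the chloroethyl arm; the two exocyclic double bonds held s-cis on ring C, high dilution and low temperature should secure it. The existing C8 and C9 centres lie outside the reacting π-array and are untouched.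

Step 15
Reactants: 23 enone
Product: 24 (1S,7S,8R)-8-(2-chloroethyl)-4,4,7,8-tetramethyl-1,2,3,4,5,6,7,8-octahydronaphthalen-1-ol
Conditions: (R)-2-methyl-CBS-oxazaborolidine (20 mol %), BH3·SMe2, THF, −20 °C; MeOH
Reagents that add atoms: none
Why: Corey–Bakshi–Shibata reduction, in which the catalyst–borane complex binds the ketone anti to the fully substituted alkenyl carbon (large group) and delivers hydride to one face under reagent control, should give the (1S)-carbinol with the hydroxyl on the face of the chloroethyl arm.

Step 16
Reactants: 24 allylic alcohol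
Product: 27 (1R,2S,4aR)-1-(2-chloroethyl)-1,2,5,5-tetramethyl-1,2,3,4,4a,5,6,7-octahydronaphthalene, via sulfonylhydrazine adduct 25 (not isolated), via allylic diazene 26 (not isolated)
Conditions: 2-O2NC6H4SO2NHNH2, PPh3, DEAD, THF, −30 °C; then rt
Reagents that add atoms: none
Why: Mitsunobu displacement by the sulfonylhydrazide inverts C1, loss of the sulfinic acid gives the monoalkyl diazene, and its retro-ene loss of dinitrogen transfers hydrogen suprafacially to C5 on the face of the C–N bond while moving the alkene to C1=C10, so the C5 stereocentre (H cis to the C8 and C9 methyl groups) should be set by chirality transfer from C1.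

Step 17
Reactants: 14 β,γ-unsaturated ketone; 27 eastern chloride
Product: 30 coupled ketone (target skeleton with a ketone next to the western quaternary carbon, hydroquinone as dimethyl ether), via potassium dienolate 28 (not isolated), via alkyl iodide 29 (not isolated)
Conditions: KN(SiMe3)2 (0.98 equiv), THF, −78 to −40 °C; then 27, NaI (20 mol %), DMPU, −40 to 40 °C
Reagents that add atoms: none
Why: Deprotonation at the doubly activated α-carbon gives the extended dienolate, which should be C-alkylated at that carbon by the primary iodide formed in situ (Finkelstein exchange) along the axial trajectory syn to the axial ring-fusion hydrogen, creating the western quaternary carbon with the two-carbon link cis to that hydrogen and keeping the alkene in ring A.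

Step 18
Reactants: 30 coupled ketone
Product: 32 dimethyl ether of the bis-desulfated target, via hydrazone 31 (not isolated)
Conditions: N2H4·H2O, KOH, diethylene glycol, 130 then 200 °C
Reagents that add atoms: none
Why: Wolff–Kishner reduction removes the ketone, and because its α-carbon is quaternary the alkene cannot move into conjugation and no stereocentre is enolizable.

Step 19
Reactants: 32 dimethyl ether
Product: 33 hydroquinone (bis-desulfated target)
Conditions: NaSEt, DMF, 150 °C; then degassed aq. HCl
Reagents that add atoms: none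
Why: SN2 demethylation of both aryl methyl ethers by thiolate avoids the acids and oxidants that would endanger the two trisubstituted alkenes.

Step 20
Reactants: 33 hydroquinone
Product: 34 target
Conditions: SO3·pyridine, pyridine, 50 °C; then H+-form cation-exchange resin, MeOH/H2O
Reagents that add atoms: sulfur trioxide–pyridine complex [O-]S(=O)(=O)[n+]1ccccc1
Why: O-Sulfation of both phenols by the SO3·pyridine complex followed by cation exchange should give the bis(hydrogen sulfate) without affecting any stereocentre.

**Compound list**

1 | 2-methylcyclohexane-1,3-dione | CC1C(=O)CCCC1=O | starting material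
2 | 6-methyl-1,4-dioxaspiro[4.5]decan-7-one (racemic) | CC1C(=O)CCCC12OCCO2 | intermediate
3 | 6-methyl-1,4-dioxaspiro[4.5]dec-7-en-7-yl trifluoromethanesulfonate (racemic) | CC1C(OS(=O)(=O)C(F)(F)F)=CCCC12OCCO2 | intermediate
4 | 6-methyl-7-vinyl-1,4-dioxaspiro[4.5]dec-7-ene (racemic) | CC1C(C=C)=CCCC12OCCO2 | intermediate
5 | 2-(chloromethyl)-1,4-dimethoxybenzene | COc1ccc(OC)c(CCl)c1 | starting material
6 | 2-(triphenyl-λ5-phosphanylidene)acetaldehyde | O=CC=P(c1ccccc1)(c1ccccc1)c1ccccc1 | starting material
7 | [1-(2,5-dimethoxyphenyl)-3-oxopropan-2-yl]triphenylphosphonium chloride | [Cl-].O=CC(Cc1cc(OC)ccc1OC)[P+](c1ccccc1)(c1ccccc1)c1ccccc1 | intermediate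
8 | 3-(2,5-dimethoxyphenyl)-2-(triphenyl-λ5-phosphanylidene)propanal | O=CC(Cc1cc(OC)ccc1OC)=P(c1ccccc1)(c1ccccc1)c1ccccc1 | intermediate
9 | acetaldehyde | CC=O | starting material
10 | (E)-2-(2,5-dimethoxybenzyl)but-2-enal | C/C=C(/C=O)Cc1cc(OC)ccc1OC | intermediate
11 | Diels–Alder aldehyde (spiroketal; 4a′-H cis to benzyl, formyl trans to 4a′-H, (6′R)-methyl cis to benzyl, C1′ epimers) | C[C@@H]1CC=C2[C@@H](CCC3(OCCO3)C2C)[C@]1(C=O)Cc1cc(OC)ccc1OC | intermediate
12 | hydrazone of 11 | C[C@@H]1CC=C2[C@@H](CCC3(OCCO3)C2C)[C@]1(C=NN)Cc1cc(OC)ccc1OC | intermediate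
13 | 5′-methyl spiroketal (5′-methyl trans to 4a′-H and to 6′-methyl, C1′ epimers) | C[C@@H]1CC=C2[C@@H](CCC3(OCCO3)C2C)[C@]1(C)Cc1cc(OC)ccc1OC | intermediate
14 | 5-(2,5-dimethoxybenzyl)-1,5,6-trimethyl-3,4,4a,5,6,7-hexahydronaphthalen-2(1H)-one ((6R), 5-methyl trans to 6-methyl and to 4a-H, C1 epimers) | C[C@@H]1CC=C2[C@@H](CCC(=O)C2C)[C@]1(C)Cc1cc(OC)ccc1OC | intermediate
15 | (S)-(−)-pulegone, (S)-5-methyl-2-(propan-2-ylidene)cyclohexan-1-one | C[C@H]1CCC(=C(C)C)C(=O)C1 | starting material
16 | (5S,6R)-5,6-dimethyl-2-(propan-2-ylidene)cyclohexan-1-one | C[C@H]1C(=O)C(=C(C)C)CC[C@@H]1C | intermediate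
17 | (5S,6R)-6-(2-chloroethyl)-5,6-dimethyl-2-(propan-2-ylidene)cyclohexan-1-one | ClCC[C@@]1(C)C(=O)C(=C(C)C)CC[C@@H]1C | intermediate
18 | (5S,6R)-6-(2-chloroethyl)-5,6-dimethyl-2-(propan-2-ylidene)cyclohexan-1-ol (OH cis to both methyl groups, major) | ClCC[C@@]1(C)[C@H](O)C(=C(C)C)CC[C@@H]1C | intermediate
19 | methyl carbonate of 18 | ClCC[C@@]1(C)[C@H](OC(=O)OC)C(=C(C)C)CC[C@@H]1C | intermediate
20 | 1-[(2R,3S)-2-(2-chloroethyl)-2,3-dimethyl-6-(propan-2-ylidene)cyclohexyl]prop-2-en-1-one (C10 epimers) | ClCC[C@@]1(C)C(C(=O)C=C)C(=C(C)C)CC[C@@H]1C | intermediate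
21 | potassium (Z)-dienolate of 20 (3-oxido-hexatriene) | ClCC[C@@]1(C)/C(=C(\[O-])C=C)C(=C(C)C)CC[C@@H]1C.[K+] | intermediate
22 | potassium cyclohexadienolate (ring D closed) | ClCC[C@@]1(C)C2=C(CC[C@@H]1C)C(C)(C)CC=C2[O-].[K+] | intermediate
23 | (7S,8R)-8-(2-chloroethyl)-4,4,7,8-tetramethyl-3,4,5,6,7,8-hexahydronaphthalen-1(2H)-one | ClCC[C@@]1(C)C2=C(CC[C@@H]1C)C(C)(C)CCC2=O | intermediate
24 | (1S,7S,8R)-8-(2-chloroethyl)-4,4,7,8-tetramethyl-1,2,3,4,5,6,7,8-octahydronaphthalen-1-ol | ClCC[C@@]1(C)C2=C(CC[C@@H]1C)C(C)(C)CC[C@@H]2O | intermediate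
25 | N-alkyl-N-(2-nitrobenzenesulfonyl)hydrazine (C1 inverted) | ClCC[C@@]1(C)C2=C(CC[C@@H]1C)C(C)(C)CC[C@H]2N(N)S(=O)(=O)c3ccccc3[N+](=O)[O-] | intermediate
26 | allylic monoalkyl diazene | ClCC[C@@]1(C)C2=C(CC[C@@H]1C)C(C)(C)CC[C@H]2N=N | intermediate
27 | (1R,2S,4aR)-1-(2-chloroethyl)-1,2,5,5-tetramethyl-1,2,3,4,4a,5,6,7-octahydronaphthalene | ClCC[C@@]1(C)C2=CCCC(C)(C)[C@H]2CC[C@@H]1C | intermediate
28 | potassium dienolate of 14 | C[C@@H]1CC=C2[C@@H](CCC([O-])=C2C)[C@]1(C)Cc1cc(OC)ccc1OC.[K+] | intermediate
29 | (1R,2S,4aR)-1-(2-iodoethyl)-1,2,5,5-tetramethyl-1,2,3,4,4a,5,6,7-octahydronaphthalene | ICC[C@@]1(C)C2=CCCC(C)(C)[C@H]2CC[C@@H]1C | intermediate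
30 | coupled ketone (both decalins joined by the ethylene link, ketone next to the western quaternary carbon, link cis to the ring-fusion H) | C[C@@H]1CC=C2[C@@H](CCC(=O)[C@@]2(C)CC[C@@]2(C)C3=CCCC(C)(C)[C@H]3CC[C@@H]2C)[C@]1(C)Cc1cc(OC)ccc1OC | intermediate
31 | hydrazone of 30 | C[C@@H]1CC=C2[C@@H](CCC(=NN)[C@@]2(C)CC[C@@]2(C)C3=CCCC(C)(C)[C@H]3CC[C@@H]2C)[C@]1(C)Cc1cc(OC)ccc1OC | intermediate
32 | dimethyl ether of the bis-desulfated target | C[C@@H]1CC=C2[C@@H](CCC[C@@]2(C)CC[C@@]2(C)C3=CCCC(C)(C)[C@H]3CC[C@@H]2C)[C@]1(C)Cc1cc(OC)ccc1OC | intermediate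
33 | hydroquinone (bis-desulfated target) | C[C@@H]1CC=C2[C@@H](CCC[C@@]2(C)CC[C@@]2(C)C3=CCCC(C)(C)[C@H]3CC[C@@H]2C)[C@]1(C)Cc1cc(O)ccc1O | intermediate
34 | target | C[C@@H]1CC=C2[C@@H](CCC[C@@]2(C)CC[C@@]2(C)C3=CCCC(C)(C)[C@H]3CC[C@@H]2C)[C@]1(C)Cc1cc(OS(=O)(=O)O)ccc1OS(=O)(=O)O | target

**Step count and risks**

Total step count: 20. Longest linear sequence: 12 steps (steps 9–20, from (S)-pulegone 15); the western branch from 1 runs through steps 1–3, 6–8 and 17–20.

The three steps most likely to fail:

Step 14 (key step). The electrocyclization may be slow because one C4 methyl group must rotate inward, so that oligomerization by intermolecular Michael addition of the dienolate to the vinyl ketone overtakes ring closure. The fallback sets out from 20 and switches to a polar, Lewis-acid-promoted closure of the same bond: Me2AlCl (1.5 equiv), CH2Cl2, −78 °C activates the vinyl ketone, C4 of the isopropylidene group attacks C3 (cationic six-membered ring closure), the tertiary C5 cation loses the C10 proton, and aqueous work-up gives the enone; it returns to the route at 23 and makes no compound outside the list (F0).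

Step 13. Ionization of the hindered carbonate may be slow because the tetrasubstituted alkene binds zerovalent palladium poorly, and direct vinyl transfer without CO insertion or β-hydride loss to a diene may take over. The fallback sets out from ketone 17 and builds the acyl group by homologation instead: dimethylsulfonium methylide (Me3S+ I−, n-BuLi, THF, −10 °C; Corey–Chaykovsky reaction) gives the spiro-epoxide F1; MgBr2·OEt2 opens it and a 1,2-hydride shift (Meinwald rearrangement) gives the β,γ-unsaturated aldehyde F2; CH2=CHMgBr adds to give the allylic alcohol F3; Dess–Martin periodinane oxidizes it, and the route is rejoined at 20.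

Step 16. The Mitsunobu displacement may fail at the hindered allylic carbinol flanked by the tetrasubstituted alkene, through elimination to a diene or SN2′ attack. The fallback sets out from 24 and delivers the hydrogen from palladium instead: formylation (HCO2H, Ac2O, pyridine) gives the allylic formate F4; Pd(acac)2 (5 mol %), PBu3, dioxane, 100 °C ionizes it anti to the formate, decarboxylation gives the palladium hydride, and hydride is delivered to the more substituted terminus C5 from the metal face, again anti to the original C1–O bond, so the same C5 configuration results and the route is rejoined at 27.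

**Further compounds**

F0 | step 14 | none | none
F1 | step 13 | spiro-epoxide of 17, (7S,8R)-8-(2-chloroethyl)-7,8-dimethyl-4-(propan-2-ylidene)-1-oxaspiro[2.5]octane (spiro epimers) | ClCC[C@@]1(C)C2(CO2)C(=C(C)C)CC[C@@H]1C
F2 | step 13 | (2R,3S)-2-(2-chloroethyl)-2,3-dimethyl-6-(propan-2-ylidene)cyclohexane-1-carbaldehyde (C1 epimers) | ClCC[C@@]1(C)C(C=O)C(=C(C)C)CC[C@@H]1C
F3 | step 13 | 1-[(2R,3S)-2-(2-chloroethyl)-2,3-dimethyl-6-(propan-2-ylidene)cyclohexyl]prop-2-en-1-ol (epimer mixture) | ClCC[C@@]1(C)C(C(O)C=C)C(=C(C)C)CC[C@@H]1C
F4 | step 16 | (1S,7S,8R)-8-(2-chloroethyl)-4,4,7,8-tetramethyl-1,2,3,4,5,6,7,8-octahydronaphthalen-1-yl formate | ClCC[C@@]1(C)C2=C(CC[C@@H]1C)C(C)(C)CC[C@@H]2OC=O
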